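(The numbers of this flask are made up; the rest is arithmetic.)

Per minute is the unit I kept for J: the share of its charge that passes into solution.

J 0.053 M; L 0.0530 mM; time 5.0 min

    J ⇌ X, rate k1*(cs1 - [X]) while solid is left; crystals form when [X] > cs1 (cs1 = 7.2 mM, k1 = 0.142 min⁻¹)
    2 X → X2 (k2 = 7.47 L mol⁻¹ min⁻¹)
    E ⇌ Q + L, settled at all times (K3 = 4.0 × 10⁻⁵ M)
    X → E + G (k4 = 0.0908 min⁻¹)
    X + L → E + L + G (k5 = 11500 L mol⁻¹ min⁻¹)
    D ⇌ G, rate k6*(cs6 - [G]) while solid is left; crystals form when [G] > cs6 (cs6 = 35 mM, k6 = 35.4 min⁻¹)

- L is the free proton; pH is minus the decimal logarithm of its molar concentration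
- percentages count the J that a species holds: one X2 counts as two
- G is meant together with its D
- for a step with 2 of a species take k times the square, and two of it per event
- solid, in amounts per volume of the solution: J, D
- at the start none of J is in solution
- what has only dissolved of J counts as not reacted
- run time (flask): 5.0 min

- part of the J that has reacted (what has only dissolved counts as not reacted) at 5.0 min
- pH of the solution at 5.0 min

With no X in solution, dissolution would pass 9.65% of the charge in 5.0 min. I called this share the feed ceiling.

At the charged L, the acid step removes X at 0.610 min⁻¹, faster than dissolution's coefficient of 0.142 min⁻¹. With the uncatalysed step added, X at that L should level off near 0.169 of its solubility. So I took dissolution, the slower of the two, as the rate-limiting step, running close to its ceiling.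

That comparison drifts. Each G brings one E, and E splits into Q and L, so the acid step quickens as L climbs. Taking E at the feed ceiling, with 4.0 × 10⁻⁵ M, I put the L at the end near 0.452 mM, which makes the acid step 5.20 min⁻¹. The charged L, smaller than that, I set aside.

My ledger, in shares of the charged J:

Into solution, at most: 9.65%

Into D: nothing, as G's solubility stands at 66.0% of the charge

Into X2: I booked nothing, as even X at its solubility pairs at 0.108 min⁻¹, slower than the acid step at the end

Still X at the end: 0.371%

Reacted, as G: 9.27%

The pH of that L: 3.34

The forecast gave 8.8%, under my figure, and pH 3.36, holding that “Dissolution is the bottleneck”.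

The simulation gave 8.86% reacted and pH 3.35. This flask closed its books with 8.84% G, 0.370% X, 0.0157% X2 and 0% D, and its reacted part stood at 0.918 of the feed ceiling. The neighbour flask, charged with 0.21 M of J for the same time, has a feed ceiling of 2.43%. The same factor put its reacted part at 2.23%. Its simulation gave 2.23%, with 98% of the charged J still there, solid or dissolved.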